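**Plan**
- Cuts, in retrosynthetic order: (a) the ester C–O bond between the malate C1 carboxyl and the chain-end oxygen; (b) the acyl–oxygen bond O1–C5 of the 5-oxooxolane ring; (c) the C–C bond between the quaternary ring carbon C2 and the exocyclic carboxyl-bearing CH, as an aldol bond.
- Enabling feature: ring atom C2 carries O1 and a carboxyl group and is followed by C3–C4–C5(=O), so C2–C5 plus the C2 carboxyl are the five carbons of 2-oxoglutaric acid with C2 as its ketone carbon. The exocyclic CH(CO2H) is the α-carbon of a C12 acyl unit. This is the acyl-thioester plus 2-oxoglutarate condensation presumed for alkylcitrate biosynthesis.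
- Forward: 12-hydroxydodecanoic acid → silyl-protected S-ethyl thioester → silylketene thioacetal. A catalytic aldol addition to dibenzyl 2-oxoglutarate joins the fragments, and the oxolanone (the only ring) closes in the same step. Then thioester → benzyl ester, desilylation, acylation with O-trifluoroacetyl-(R)-malic anhydride, hydrogenolysis.
- Stereochemistry: the quaternary centre is set by Cu(OTf)2/(S,S)-tBu-box (divalent copper), the neighbouring CH centre by syn diastereoselection in the same bond formation; the malate centre is bought as (R)-malic acid.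

Key step: step 5

Assumption: the (S,S) ligand is taken to expose the si face of the chelated keto ester, as the square-planar chelate model for pyruvate esters predicts; the mirror-image ligand would be used if the opposite sense were found.

**Step 1**
Reactants: 1 2-oxoglutaric acid
Product: 2 dibenzyl 2-oxopentanedioate
Conditions: BnBr, dicyclohexylamine, DMF, rt → 50 °C
Reagents that add atoms: benzyl bromide, BrCc1ccccc1
Why: SN2 O-alkylation of the bis(dicyclohexylammonium) carboxylate esterifies both acids without touching the ketone, and benzyl esters allow hydrogenolytic release at the end.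

**Step 2**
Reactants: 3 12-hydroxydodecanoic acid
Product: 5 12-[(tert-butyldiphenylsilyl)oxy]dodecanoic acid, via bis-silylated ester 4 (not isolated)
Conditions: TBDPSCl (2.2 equiv), imidazole, DMF, rt; then K2CO3, MeOH/THF/H2O, rt; 1 M HCl to pH 3
Reagents that add atoms: tert-butyl(chloro)diphenylsilane, CC(C)(C)[Si](Cl)(c1ccccc1)c1ccccc1
Why: Silylation of both the hydroxyl and the carboxyl followed by selective solvolysis of the labile silyl ester should leave the robust primary silyl ether (silyl ether protection).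

**Step 3**
Reactants: 5 12-[(tert-butyldiphenylsilyl)oxy]dodecanoic acid
Product: 6 S-ethyl 12-[(tert-butyldiphenylsilyl)oxy]dodecanethioate
Conditions: EtSH, DCC, DMAP (cat.), CH2Cl2, 0 °C → rt
Reagents that add atoms: ethanethiol, CCS
Why: Steglich-type carbodiimide coupling transfers the acyl group to the thiol and gives the thioester that serves as the acyl-thioester donor of the key step.

**Step 4**
Reactants: 6 S-ethyl 12-[(tert-butyldiphenylsilyl)oxy]dodecanethioate
Product: 7 (1Z)-12-[(tert-butyldiphenylsilyl)oxy]-1-(ethylsulfanyl)-1-[(trimethylsilyl)oxy]dodec-1-ene (chain cis to sulfur)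
Conditions: LiN(iPr)2, TMSCl (in situ quench), THF, −78 °C; pentane, filtration, concentration, used crude
Reagents that add atoms: chlorotrimethylsilane, C[Si](C)(C)Cl
Why: Kinetic deprotonation of the thioester with O-silylation of the enolate (silylketene acetal formation) should give mainly the isomer with the chain cis to sulfur, and the following addition is expected to be syn-selective for either geometry.

**Step 5**
Reactants: 2 dibenzyl 2-oxopentanedioate; 7 (1Z)-12-[(tert-butyldiphenylsilyl)oxy]-1-(ethylsulfanyl)-1-[(trimethylsilyl)oxy]dodec-1-ene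
Product: 10 benzyl (2S)-2-[(2S)-12-[(tert-butyldiphenylsilyl)oxy]-1-(ethylsulfanyl)-1-oxododecan-2-yl]-5-oxooxolane-2-carboxylate, via silyl ether adduct 8 (not isolated), via hydroxy triester 9 (not isolated)
Conditions: Cu(OTf)2 (10 mol%), (S,S)-tBu-box [2,2'-(propane-2,2-diyl)bis((4S)-4-tert-butyl-4,5-dihydrooxazole)] (11 mol%), THF, −78 °C; then 1 M HCl, THF, rt; then TsOH·H2O (cat.), PhMe, 60 °C
Reagents that add atoms: none
Why: The ketone and adjacent ester carbonyls of 2 should bind the divalent copper bis(oxazoline) complex as a five-membered chelate in a distorted square plane, the tert-butyl group of the (S,S) ligand covers the re face of the ketone, and 7 adds to the si face through an open transition state, silicon passing to the new tertiary oxygen to release the catalyst. The closest known reaction type is the copper bis(oxazoline)-catalysed enantioselective Mukaiyama aldol addition of substituted thioester silylketene acetals to pyruvate esters, a thioester-to-2-oxo-ester condensation that mirrors the acyl-thioester plus 2-oxoglutarate step presumed in alkylcitrate biosynthesis. The quaternary centre (S) is controlled by the ligand, and the adjacent CH centre (S) by the syn simple diastereoselection of this reaction class, so both centres arise in one bond formation. After hydrolysis of the silyl ether, the tertiary hydroxyl closes the oxolanone ring by 5-exo-trig lactonisation onto the γ-benzyl ester with loss of benzyl alcohol, helped by the fully substituted carbinol carbon (Thorpe–Ingold effect). The step needs activation of the ketone rather than the distal ester (the five-membered chelate is favoured over a seven-membered one) and γ-lactone rather than β-lactone formation with the thioester (ring strain decides); the silyl ether, the thioester and the α-benzyl ester should survive the catalytic acid.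

**Step 6**
Reactants: 10 benzyl (2S)-2-[(2S)-12-[(tert-butyldiphenylsilyl)oxy]-1-(ethylsulfanyl)-1-oxododecan-2-yl]-5-oxooxolane-2-carboxylate
Product: 11 benzyl (2S)-2-[(2S)-1-(benzyloxy)-12-[(tert-butyldiphenylsilyl)oxy]-1-oxododecan-2-yl]-5-oxooxolane-2-carboxylate
Conditions: AgO2CCF3, BnOH, PhMe, 60 °C, dark
Reagents that add atoms: benzyl alcohol, OCc1ccccc1
Why: Thiophilic monovalent silver activates the thioester sulfur so that benzyl alcohol displaces silver ethanethiolate (silver-promoted thioester alcoholysis) under non-basic conditions that avoid enolisation of the α-centre and retro-aldol cleavage.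

**Step 7**
Reactants: 11 benzyl (2S)-2-[(2S)-1-(benzyloxy)-12-[(tert-butyldiphenylsilyl)oxy]-1-oxododecan-2-yl]-5-oxooxolane-2-carboxylate
Product: 12 benzyl (2S)-2-[(2S)-1-(benzyloxy)-12-hydroxy-1-oxododecan-2-yl]-5-oxooxolane-2-carboxylate
Conditions: HF·pyridine, pyridine, THF, 0 °C → rt
Reagents that add atoms: none
Why: Fluoride-driven desilylation under buffered, non-basic conditions should free the primary alcohol while the lactone and both benzyl esters remain intact.

**Step 8**
Reactants: 13 (R)-malic acid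
Product: 14 (3R)-2,5-dioxooxolan-3-yl trifluoroacetate
Conditions: (CF3CO)2O (neat), 0 °C → rt; evaporation, co-evaporation with PhMe
Reagents that add atoms: trifluoroacetic anhydride, O=C(OC(=O)C(F)(F)F)C(F)(F)F
Why: Trifluoroacetic anhydride acylates the hydroxyl and dehydrates the diacid to the five-membered cyclic anhydride without breaking a bond at the stereocentre, so the configuration is retained.

**Step 9**
Reactants: 12 benzyl (2S)-2-[(2S)-1-(benzyloxy)-12-hydroxy-1-oxododecan-2-yl]-5-oxooxolane-2-carboxylate; 14 (3R)-2,5-dioxooxolan-3-yl trifluoroacetate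
Product: 16 (3R)-4-{[(11S)-12-(benzyloxy)-11-[(2S)-2-(benzyloxycarbonyl)-5-oxooxolan-2-yl]-12-oxododecyl]oxy}-3-hydroxy-4-oxobutanoic acid, via trifluoroacetate half ester 15 (not isolated)
Conditions: 14 (2 equiv), CH2Cl2, 0 °C → rt, no base; then THF/H2O, rt
Reagents that add atoms: none
Why: Regioselective anhydride alcoholysis is expected because the primary alcohol attacks the carbonyl next to the trifluoroacetoxy-bearing carbon, the more electrophilic one, giving the 1-ester with the 4-acid free; the labile trifluoroacetate is then hydrolysed, and the absence of base avoids elimination to a maleate.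

**Step 10**
Reactants: 16 (3R)-4-{[(11S)-12-(benzyloxy)-11-[(2S)-2-(benzyloxycarbonyl)-5-oxooxolan-2-yl]-12-oxododecyl]oxy}-3-hydroxy-4-oxobutanoic acid
Product: 17 (2S)-2-[(1S)-1-carboxy-11-{[(2R)-3-carboxy-2-hydroxypropanoyl]oxy}undecyl]-5-oxooxolane-2-carboxylic acid
Conditions: H2 (1 atm), 10% Pd/C, EtOAc, rt
Reagents that add atoms: none
Why: Catalytic hydrogenolysis should cleave both benzyl esters under neutral conditions that leave the lactone, the malate alkyl ester, the free hydroxyl and all three stereocentres untouched.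

**Compound list**
1 | 2-oxoglutaric acid (2-oxopentanedioic acid) | O=C(O)CCC(=O)C(=O)O | starting material
2 | dibenzyl 2-oxopentanedioate | O=C(CCC(=O)C(=O)OCc1ccccc1)OCc1ccccc1 | intermediate
3 | 12-hydroxydodecanoic acid | OCCCCCCCCCCCC(=O)O | starting material
4 | tert-butyldiphenylsilyl 12-[(tert-butyldiphenylsilyl)oxy]dodecanoate | CC(C)(C)[Si](c1ccccc1)(c1ccccc1)OCCCCCCCCCCCC(=O)O[Si](c1ccccc1)(c1ccccc1)C(C)(C)C | intermediate
5 | 12-[(tert-butyldiphenylsilyl)oxy]dodecanoic acid | CC(C)(C)[Si](c1ccccc1)(c1ccccc1)OCCCCCCCCCCCC(=O)O | intermediate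
6 | S-ethyl 12-[(tert-butyldiphenylsilyl)oxy]dodecanethioate | CC(C)(C)[Si](c1ccccc1)(c1ccccc1)OCCCCCCCCCCCC(=O)SCC | intermediate
7 | (1Z)-12-[(tert-butyldiphenylsilyl)oxy]-1-(ethylsulfanyl)-1-[(trimethylsilyl)oxy]dodec-1-ene | CCS/C(O[Si](C)(C)C)=C\CCCCCCCCCCO[Si](c1ccccc1)(c1ccccc1)C(C)(C)C | intermediate
8 | dibenzyl (2S)-2-[(2S)-12-[(tert-butyldiphenylsilyl)oxy]-1-(ethylsulfanyl)-1-oxododecan-2-yl]-2-[(trimethylsilyl)oxy]pentanedioate | CC(C)(C)[Si](c1ccccc1)(c1ccccc1)OCCCCCCCCCC[C@H](C(=O)SCC)[C@](O[Si](C)(C)C)(C(=O)OCc1ccccc1)CCC(=O)OCc1ccccc1 | intermediate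
9 | dibenzyl (2S)-2-[(2S)-12-[(tert-butyldiphenylsilyl)oxy]-1-(ethylsulfanyl)-1-oxododecan-2-yl]-2-hydroxypentanedioate | CC(C)(C)[Si](c1ccccc1)(c1ccccc1)OCCCCCCCCCC[C@H](C(=O)SCC)[C@](O)(C(=O)OCc1ccccc1)CCC(=O)OCc1ccccc1 | intermediate
10 | benzyl (2S)-2-[(2S)-12-[(tert-butyldiphenylsilyl)oxy]-1-(ethylsulfanyl)-1-oxododecan-2-yl]-5-oxooxolane-2-carboxylate | CC(C)(C)[Si](c1ccccc1)(c1ccccc1)OCCCCCCCCCC[C@H](C(=O)SCC)[C@]1(C(=O)OCc2ccccc2)CCC(=O)O1 | intermediate
11 | benzyl (2S)-2-[(2S)-1-(benzyloxy)-12-[(tert-butyldiphenylsilyl)oxy]-1-oxododecan-2-yl]-5-oxooxolane-2-carboxylate | CC(C)(C)[Si](c1ccccc1)(c1ccccc1)OCCCCCCCCCC[C@H](C(=O)OCc1ccccc1)[C@]1(C(=O)OCc2ccccc2)CCC(=O)O1 | intermediate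
12 | benzyl (2S)-2-[(2S)-1-(benzyloxy)-12-hydroxy-1-oxododecan-2-yl]-5-oxooxolane-2-carboxylate | OCCCCCCCCCC[C@H](C(=O)OCc1ccccc1)[C@]1(C(=O)OCc2ccccc2)CCC(=O)O1 | intermediate
13 | (R)-malic acid (D-malic acid) | O=C(O)C[C@@H](O)C(=O)O | starting material
14 | (3R)-2,5-dioxooxolan-3-yl trifluoroacetate | O=C1C[C@@H](OC(=O)C(F)(F)F)C(=O)O1 | intermediate
15 | (3R)-4-{[(11S)-12-(benzyloxy)-11-[(2S)-2-(benzyloxycarbonyl)-5-oxooxolan-2-yl]-12-oxododecyl]oxy}-4-oxo-3-(trifluoroacetoxy)butanoic acid | O=C(O)C[C@@H](OC(=O)C(F)(F)F)C(=O)OCCCCCCCCCC[C@H](C(=O)OCc1ccccc1)[C@]1(C(=O)OCc2ccccc2)CCC(=O)O1 | intermediate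
16 | (3R)-4-{[(11S)-12-(benzyloxy)-11-[(2S)-2-(benzyloxycarbonyl)-5-oxooxolan-2-yl]-12-oxododecyl]oxy}-3-hydroxy-4-oxobutanoic acid | O=C(O)C[C@@H](O)C(=O)OCCCCCCCCCC[C@H](C(=O)OCc1ccccc1)[C@]1(C(=O)OCc2ccccc2)CCC(=O)O1 | intermediate
17 | (2S)-2-[(1S)-1-carboxy-11-{[(2R)-3-carboxy-2-hydroxypropanoyl]oxy}undecyl]-5-oxooxolane-2-carboxylic acid | O=C(O)C[C@@H](O)C(=O)OCCCCCCCCCC[C@H](C(=O)O)[C@]1(C(=O)O)CCC(=O)O1 | target

**Step count and risks**
Total steps: 10. Longest linear sequence: 8 steps (steps 2, 3, 4, 5, 6, 7, 9, 10, from compound 3).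

Steps most likely to fail:

1. Step 5. The distal benzyl ester of 2 may compete for copper, which would slow turnover and erode face selectivity at the ketone, and lactonisation may stay incomplete. The fallback sets out from 7 and comes back at 10, with the distal carboxyl masked as a terminal alkene. But-3-enylmagnesium bromide added to dibenzyl oxalate (THF, −78 °C) would give benzyl 2-oxohex-5-enoate F1. The same copper-catalysed addition of 7 to F1 should give benzyl (2S)-2-[(2S)-12-[(tert-butyldiphenylsilyl)oxy]-1-(ethylsulfanyl)-1-oxododecan-2-yl]-2-[(trimethylsilyl)oxy]hex-5-enoate F2, and 1 M HCl in THF would hydrolyse it to the corresponding 2-hydroxy ester F3. Ozonolysis (O3, CH2Cl2, −78 °C; Me2S) should give benzyl (2S)-2-[(2S)-12-[(tert-butyldiphenylsilyl)oxy]-1-(ethylsulfanyl)-1-oxododecan-2-yl]-5-hydroxyoxolane-2-carboxylate F4 directly, by ring closure of the hydroxy aldehyde. Lactol oxidation (TEMPO cat., PhI(OAc)2, CH2Cl2) would then return 10.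

2. Step 6. Alcoholysis at the hindered acyl carbon, flanked by the quaternary centre, may be slow, so that acid-promoted loss of the silyl ether or opening of the lactone by benzyl alcohol competes. The fallback sets out from 10 and comes back at 11, replacing acyl substitution by reduction and oxidation. Fukuyama reduction (Et3SiH, 10% Pd/C, acetone, rt) would give benzyl (2S)-2-[(2S)-12-[(tert-butyldiphenylsilyl)oxy]-1-oxododecan-2-yl]-5-oxooxolane-2-carboxylate F5. Pinnick oxidation (NaClO2, NaH2PO4, 2-methylbut-2-ene, tBuOH/H2O) would give (2S)-2-[(2S)-2-(benzyloxycarbonyl)-5-oxooxolan-2-yl]-12-[(tert-butyldiphenylsilyl)oxy]dodecanoic acid F6. Benzylation (BnBr, KHCO3, DMF) would then return 11.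

3. Step 9. The alcohol may attack the distal anhydride carbonyl (wrong regiochemistry), trifluoroacetate may be eliminated to a maleate, or the uncatalysed acylation may stall. The fallback sets out from 12 (with 13) and comes back at 17; it fixes the regiochemistry by construction through carboxylate alkylation. Compound 13 with 2,2-dimethoxypropane and TsOH would give [(4R)-2,2-dimethyl-5-oxo-1,3-dioxolan-4-yl]acetic acid F7. Benzylation (BnBr, Et3N, acetone) would give benzyl [(4R)-2,2-dimethyl-5-oxo-1,3-dioxolan-4-yl]acetate F8, and AcOH/H2O at 40 °C would open it to (2R)-4-(benzyloxy)-2-hydroxy-4-oxobutanoic acid F9. Alcohol 12 would be converted (I2, PPh3, imidazole, CH2Cl2) into benzyl (2S)-2-[(2S)-1-(benzyloxy)-12-iodo-1-oxododecan-2-yl]-5-oxooxolane-2-carboxylate F10. The pre-formed caesium carboxylate of F9 (CsHCO3, DMF, rt, no excess base) would alkylate on the carboxylate oxygen with F10 to give 4-benzyl 1-{(11S)-12-(benzyloxy)-11-[(2S)-2-(benzyloxycarbonyl)-5-oxooxolan-2-yl]-12-oxododecyl} (2R)-2-hydroxybutanedioate F11. Hydrogenolysis (H2, 10% Pd/C, EtOAc) would then give 17.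

**Further compounds**
F1 | step 5 | benzyl 2-oxohex-5-enoate | C=CCCC(=O)C(=O)OCc1ccccc1
F2 | step 5 | benzyl (2S)-2-[(2S)-12-[(tert-butyldiphenylsilyl)oxy]-1-(ethylsulfanyl)-1-oxododecan-2-yl]-2-[(trimethylsilyl)oxy]hex-5-enoate | CC(C)(C)[Si](c1ccccc1)(c1ccccc1)OCCCCCCCCCC[C@H](C(=O)SCC)[C@](O[Si](C)(C)C)(C(=O)OCc1ccccc1)CCC=C
F3 | step 5 | benzyl (2S)-2-[(2S)-12-[(tert-butyldiphenylsilyl)oxy]-1-(ethylsulfanyl)-1-oxododecan-2-yl]-2-hydroxyhex-5-enoate | CC(C)(C)[Si](c1ccccc1)(c1ccccc1)OCCCCCCCCCC[C@H](C(=O)SCC)[C@](O)(C(=O)OCc1ccccc1)CCC=C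
F4 | step 5 | benzyl (2S)-2-[(2S)-12-[(tert-butyldiphenylsilyl)oxy]-1-(ethylsulfanyl)-1-oxododecan-2-yl]-5-hydroxyoxolane-2-carboxylate | CC(C)(C)[Si](c1ccccc1)(c1ccccc1)OCCCCCCCCCC[C@H](C(=O)SCC)[C@]1(C(=O)OCc2ccccc2)CCC(O)O1
F5 | step 6 | benzyl (2S)-2-[(2S)-12-[(tert-butyldiphenylsilyl)oxy]-1-oxododecan-2-yl]-5-oxooxolane-2-carboxylate | CC(C)(C)[Si](c1ccccc1)(c1ccccc1)OCCCCCCCCCC[C@H](C=O)[C@]1(C(=O)OCc2ccccc2)CCC(=O)O1
F6 | step 6 | (2S)-2-[(2S)-2-(benzyloxycarbonyl)-5-oxooxolan-2-yl]-12-[(tert-butyldiphenylsilyl)oxy]dodecanoic acid | CC(C)(C)[Si](c1ccccc1)(c1ccccc1)OCCCCCCCCCC[C@H](C(=O)O)[C@]1(C(=O)OCc2ccccc2)CCC(=O)O1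
F7 | step 9 | [(4R)-2,2-dimethyl-5-oxo-1,3-dioxolan-4-yl]acetic acid | CC1(C)O[C@H](CC(=O)O)C(=O)O1
F8 | step 9 | benzyl [(4R)-2,2-dimethyl-5-oxo-1,3-dioxolan-4-yl]acetate | CC1(C)O[C@H](CC(=O)OCc2ccccc2)C(=O)O1
F9 | step 9 | (2R)-4-(benzyloxy)-2-hydroxy-4-oxobutanoic acid | O=C(OCc1ccccc1)C[C@@H](O)C(=O)O
F10 | step 9 | benzyl (2S)-2-[(2S)-1-(benzyloxy)-12-iodo-1-oxododecan-2-yl]-5-oxooxolane-2-carboxylate | ICCCCCCCCCC[C@H](C(=O)OCc1ccccc1)[C@]1(C(=O)OCc2ccccc2)CCC(=O)O1
F11 | step 9 | 4-benzyl 1-{(11S)-12-(benzyloxy)-11-[(2S)-2-(benzyloxycarbonyl)-5-oxooxolan-2-yl]-12-oxododecyl} (2R)-2-hydroxybutanedioate | O=C(OCc1ccccc1)C[C@@H](O)C(=O)OCCCCCCCCCC[C@H](C(=O)OCc1ccccc1)[C@]1(C(=O)OCc2ccccc2)CCC(=O)O1
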